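**Plan**

Numbering: ring A is C1–C2–C3–C4–C5–C10, ring B is C5–C6–C7–C8–C9–C10, C14 on C10, C15 on C4, acrylate C11(=C13)–C12 on C7; β is the face carrying the C10 methyl group.
Enabling feature: C8 is a carbinol carbon that can come from an aldehyde and C7 is the β-carbon of the C11–C12 enoate, so both ends of the C7–C8 bond of ring B are electrophilic; a reductive ketyl–olefin closure joins them, and an acetoxy group on C13 lets the enolate regenerate the C11=C13 methylene.
Cuts, in retrosynthetic order: acetyl and silyl groups; C7–C8 (ring B); C8=O from a C10 allyl arm; C7=C11/C13–OAc from a C7 aldehyde (C7–C11 bond, acetate transposition); C6–O from a C5 vinyl group; C5–C6 and C10–C9 by conjugate addition and enolate allylation; C5=C10 by ring-closing metathesis; C1–C10 by Grignard addition to a lactol from (R)-linalool.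
Forward: ring A is made first as an enantiopure cyclohexenone, then receives the C5 vinyl and C10 allyl arms, the C1 and C6 oxygens and the enoate arm; ring B closes last.
Stereochemistry: C4 comes from (R)-linalool; C5 is set anti to the C4 silyloxy group, C10 anti to the C5 vinyl group, C1 by hydride attack on the α face, C6 by C4–OH-directed epoxidation; a 4,6-O-silylene then fixes ring A so that C7 and C8 arise in a chair with all ring B substituents equatorial.

Key step: step 17

Remark: commercial (R)-(−)-linalool of high enantiomeric purity is assumed; 4, 6, 7 and 25 are carried as mixtures at centres that are destroyed later (anomeric carbon, C1 carbinol before step 4, C7 carbinol).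

**Route**

Step 1
Reactants: 1 (R)-(−)-linalool
Product: 4 (5R)-5-ethenyl-5-methyloxolan-2-ol, via ozonide 2 (not isolated), via hydroxy aldehyde 3 (not isolated)
Conditions: O3, CH2Cl2, −78 °C, Sudan Red 7B end point; then Me2S, −78 °C → rt
Reagents that add atoms: ozone, [O-][O+]=O
Why: Ozonolysis with reductive work-up is chemoselective for the electron-rich trisubstituted alkene over the monosubstituted vinyl group when ozone is dosed to a dye end point, and the γ-hydroxy aldehyde closes spontaneously to the five-membered lactol, the tertiary carbinol centre (later C4) being untouched.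

Step 2
Reactants: 4 (5R)-5-ethenyl-5-methyloxolan-2-ol; 5 isopropenylmagnesium bromide
Product: 6 (6R)-2,6-dimethylocta-1,7-diene-3,6-diol
Conditions: 5 (3 equiv), THF, 0 °C → rt; aq. NH4Cl
Reagents that add atoms: none
Why: Grignard addition to the ring-opened aldehyde form of the lactol (one equivalent of 5 is spent on the lactol O–H) forms the C1–C10 bond, and the new carbinol centre, formed without control, is erased by the oxidation in step 4.

Step 3
Reactants: 6 (6R)-2,6-dimethylocta-1,7-diene-3,6-diol
Product: 7 (4R)-2,4-dimethylcyclohex-2-ene-1,4-diol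
Conditions: (H2IMes)(PCy3)Cl2Ru=CHPh (second-generation Grubbs catalyst, 3 mol%), CH2Cl2 (10 mM), 40 °C
Reagents that add atoms: none
Why: Ring-closing metathesis of the 1,1-disubstituted and the monosubstituted alkene closes six-membered ring A with a trisubstituted C5=C10 double bond and loss of ethene, a closure that free allylic hydroxyl groups tolerate and that forms no stereocentre.

Step 4
Reactants: 7 (4R)-2,4-dimethylcyclohex-2-ene-1,4-diol
Product: 8 (4R)-4-hydroxy-2,4-dimethylcyclohex-2-en-1-one
Conditions: MnO2 (activated, 15 equiv), CH2Cl2, rt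
Reagents that add atoms: none
Why: Allylic oxidation with MnO2 takes only the secondary allylic alcohol, since the tertiary C4 carbinol cannot be oxidised and the neutral conditions allow no allylic transposition.

Step 5
Reactants: 8 (4R)-4-hydroxy-2,4-dimethylcyclohex-2-en-1-one
Product: 9 (4R)-2,4-dimethyl-4-(trimethylsilyloxy)cyclohex-2-en-1-one
Conditions: Me3SiCl, imidazole, DMF, 0 °C → rt
Reagents that add atoms: chlorotrimethylsilane, C[Si](C)(C)Cl
Why: Silyl ether formation masks the tertiary hydroxyl so that it cannot steer the organometallic reagent of step 6 to its own face, and the group falls off later under mild acid.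

Step 6
Reactants: 9 (4R)-2,4-dimethyl-4-(trimethylsilyloxy)cyclohex-2-en-1-one; 10 vinylmagnesium bromide
Product: 11 (3R,4R)-3-ethenyl-2,4-dimethyl-1,4-bis(trimethylsilyloxy)cyclohex-1-ene
Conditions: 10 (2 equiv), CuBr·SMe2 (10 mol%), Me3SiCl (2.5 equiv), HMPA (2.5 equiv), THF, −78 °C; Et3N, cold aq. NaHCO3
Reagents that add atoms: chlorotrimethylsilane, C[Si](C)(C)Cl
Why: Copper-catalysed, chlorosilane-accelerated conjugate addition of the vinyl Grignard reagent should form the C5–C6 bond anti to the C4 silyloxy group (the C–O bond sits pseudoaxial and antiperiplanar to the incoming nucleophile), so the vinyl group ends up cis to the C4 methyl group, and the enolate is captured regiospecifically as its silyl enol ether.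

Step 7
Reactants: 11 (3R,4R)-3-ethenyl-2,4-dimethyl-1,4-bis(trimethylsilyloxy)cyclohex-1-ene; 12 allyl bromide
Product: 15 (2R,3R,4R)-3-ethenyl-4-hydroxy-2,4-dimethyl-2-(prop-2-enyl)cyclohexan-1-one, via lithium enolate 13 (not isolated), via silyl ether ketone 14 (not isolated)
Conditions: MeLi (1.05 equiv), THF, 0 °C; 12 (3 equiv), HMPA, −78 → 0 °C; then 1 M HCl, THF, rt
Reagents that add atoms: none
Why: Methyllithium releases the regiodefined tetrasubstituted lithium enolate, whose C-allylation (enolate alkylation) should occur on the face opposite the adjacent C5 vinyl and the C4 methyl groups, setting the C10 quaternary centre with allyl trans to vinyl, and dilute acid then cleaves the tertiary trimethylsilyl ether.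

Step 8
Reactants: 15 (2R,3R,4R)-3-ethenyl-4-hydroxy-2,4-dimethyl-2-(prop-2-enyl)cyclohexan-1-one
Product: 16 ring A 1β,4α-diol (C1 alcohol cis to the C10 methyl group)
Conditions: NaBH4, MeOH, −20 → 0 °C
Reagents that add atoms: none
Why: Hydride reduction with the small reagent NaBH4 should occur on the α face of the carbonyl, because the β face is screened in either ring chair (by the axial C10 methyl group in one, by the syn-axial C5 vinyl group in the other), which gives the 1β-alcohol.

Step 9
Reactants: 16 ring A 1β,4α-diol
Product: 17 1-O-tert-butyldimethylsilyl ether of 16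
Conditions: t-BuMe2SiOTf (1.1 equiv), 2,6-lutidine, CH2Cl2, −78 °C
Reagents that add atoms: tert-butyldimethylsilyl trifluoromethanesulfonate, CC(C)(C)[Si](C)(C)OS(=O)(=O)C(F)(F)F
Why: Silyl ether formation at low temperature takes the secondary C1 hydroxyl in preference to the hindered tertiary C4 hydroxyl, which must stay free for step 10.

Step 10
Reactants: 17 1-O-tert-butyldimethylsilyl ether of 16
Product: 18 C6–C7 epoxide of 17 (epoxide oxygen on C6 syn to the C4 oxygen)
Conditions: VO(acac)2 (5 mol%), t-BuOOH (1.5 equiv), CH2Cl2, 0 °C → rt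
Reagents that add atoms: tert-butyl hydroperoxide, CC(C)(C)OO
Why: In this hydroxyl-directed vanadium-catalysed epoxidation the C4 vanadate can deliver oxygen only to the homoallylic vinyl group (the allyl group is out of reach), through a chair-like transition state in which C5–C10 is equatorial and C6–H rather than C7 faces the axial C4 methyl group, which should give the C6 configuration drawn.

Step 11
Reactants: 18 C6–C7 epoxide of 17
Product: 19 4,6,7-triol
Conditions: HClO4 (cat.), THF/H2O 3:1, 0 °C → rt
Reagents that add atoms: water, O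
Why: Acid-catalysed epoxide hydrolysis proceeds by attack of water at the unhindered primary C7, so the C6–O bond and its configuration are retained.

Step 12
Reactants: 19 4,6,7-triol
Product: 21 4,6-O-(di-tert-butylsilanediyl)-7-O-triethylsilyl derivative of 19, via 7-O-triethylsilyl triol 20 (not isolated)
Conditions: Et3SiOTf (1.05 equiv), 2,6-lutidine (5 equiv), CH2Cl2, −78 °C; then t-Bu2Si(OTf)2 (1.3 equiv), −78 → 25 °C
Reagents that add atoms: triethylsilyl trifluoromethanesulfonate, CC[Si](CC)(CC)OS(=O)(=O)C(F)(F)F; di-tert-butylsilyl bis(trifluoromethanesulfonate), CC(C)(C)[Si](OS(=O)(=O)C(F)(F)F)(OS(=O)(=O)C(F)(F)F)C(C)(C)C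
Why: Silyl ether formation takes the primary hydroxyl first at −78 °C, and the bis-triflate then bridges the syn-disposed C4 and C6 hydroxyls as a six-membered silylene, which also fixes ring A in the chair that carries C6 and C9 equatorial.

Step 13
Reactants: 21 4,6-O-silylene 7-O-triethylsilyl ether
Product: 22 C7 aldehyde (formyl group on C6 of the silylene ring)
Conditions: (COCl)2 (3 equiv), DMSO (6 equiv), CH2Cl2, −78 → −30 °C; Et3N (10 equiv), → 0 °C
Reagents that add atoms: none
Why: Swern oxidation converts a primary triethylsilyl ether directly into the aldehyde while the silylene and the tert-butyldimethylsilyl ether are inert, and C6, which carries the formyl group equatorial on the silylene ring, has no driving force to epimerise.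

Step 14
Reactants: 22 C7 aldehyde; 23 methyl propiolate
Product: 25 C7 carbinol bearing the C11(=C13H2)–CO2Me acrylate, via vinylalane 24 (not isolated)
Conditions: i-Bu2AlH (1.8 equiv), HMPA (2 equiv), THF, 0 °C; 23 (2.0 equiv), 0 °C, 1 h; then 22, 0 °C → rt; aq. potassium sodium tartrate KNaC4H4O6
Reagents that add atoms: none
Why: Hydroalumination of methyl propiolate gives the α-aluminoacrylate, which adds to the hindered aldehyde to form the C7–C11 bond (a Morita–Baylis–Hillman-type adduct made by the vinylalane route), and the C7 carbinol mixture converges in step 15.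

Step 15
Reactants: 25 C7 carbinol acrylate
Product: 27 methyl (E)-2-(acetoxymethyl)enoate with the C10 allyl arm, via secondary acetate 26 (not isolated)
Conditions: Ac2O, Et3N, DMAP (cat.), CH2Cl2, 0 °C; solvent changed to THF, DABCO (1 equiv), 65 °C
Reagents that add atoms: acetic anhydride, CC(=O)OC(C)=O
Why: Acetylation followed by the DABCO-mediated SN2′/SN2 1,3-transposition of a Morita–Baylis–Hillman acetate moves the acetoxy group to C13 and the double bond to C7=C11, the conjugated trisubstituted (E)-enoate being the thermodynamic product, and the C7 stereocentre disappears.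

Step 16
Reactants: 27 methyl (E)-2-(acetoxymethyl)enoate with the C10 allyl arm
Product: 29 C8 aldehyde (cyclisation precursor), via ozonide 28 (not isolated)
Conditions: O3, CH2Cl2, −78 °C, Sudan Red 7B end point; PPh3, −78 °C → rt
Reagents that add atoms: ozone, [O-][O+]=O
Why: Ozonolysis with reductive work-up cleaves the electron-rich monosubstituted alkene of the allyl arm selectively, since the trisubstituted enoate, deactivated by the ester and the acetoxymethyl group, reacts far more slowly when ozone is dosed to a dye end point.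

Step 17
Reactants: 29 C8 aldehyde (cyclisation precursor)
Product: 31 methyl 1β-(tert-butyldimethylsilyloxy)-4α,6α-(di-tert-butylsilanediyldioxy)-8α-hydroxyeudesm-11(13)-en-12-oate, via samarium enolate 30 (not isolated)
Conditions: SmI2 (2.5 equiv, 0.1 M in THF), THF, −78 °C, no proton source; then aq. NH4Cl
Reagents that add atoms: none
Why: Divalent samarium transfers one electron to the C8 aldehyde, the ketyl radical adds to C7 (the enoate β-carbon), a second electron turns the C11 radical into the samarium enolate, and this expels the C13 acetate (E1cB), so the C11=C13 acrylate appears together with the C7–C8 bond. The closest known reaction type is the SmI2 ketyl–olefin cyclisation onto α,β-unsaturated esters, here terminated by β-elimination. Ring B closes in the 6-exo-trig mode through a chair in which the 4,6-O-silylene has already fixed ring A and holds the C6 oxygen equatorial. C7 is controlled by C6 and the ring fusion, the C11 arm taking the equatorial site trans to the C6 oxygen; C8 is controlled by the same chair, the ketyl oxygen lying equatorial and anti to the ester-bearing alkene carbon to avoid dipole and steric repulsion, which places it trans to C7. The step needs the aldehyde to be reduced before the enoate or its allylic acetate, which the much easier reduction of an aldehyde by SmI2 in THF without HMPA should secure, and it needs elimination to outrun enolate protonation, which the absence of a proton source secures.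

Step 18
Reactants: 31 8α-alcohol
Product: 32 8-O-acetate of 31
Conditions: Ac2O, pyridine, DMAP (cat.), CH2Cl2, 0 °C → rt
Reagents that add atoms: acetic anhydride, CC(=O)OC(C)=O
Why: Acylation under nucleophilic catalysis takes the only free hydroxyl group, the equatorial C8 alcohol.

Step 19
Reactants: 32 8-O-acetate of 31
Product: 33 CNP0272656.1, methyl 8α-acetoxy-1β,4α,6α-trihydroxyeudesm-11(13)-en-12-oate
Conditions: HF·pyridine, pyridine/THF, 0 °C → rt
Reagents that add atoms: none
Why: Fluoride-mediated desilylation removes the silylene and the silyl ether under mildly acidic conditions in which the acetate cannot migrate and the acrylate and methyl ester are untouched.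

**Compound list**

1 | (R)-(−)-linalool, (3R)-3,7-dimethylocta-1,6-dien-3-ol | C=C[C@](C)(O)CCC=C(C)C | starting material
2 | secondary ozonide of 1 at the trisubstituted alkene | C=C[C@](C)(O)CCC1OC(C)(C)OO1 | intermediate
3 | (4R)-4-hydroxy-4-methylhex-5-enal | C=C[C@](C)(O)CCC=O | intermediate
4 | (5R)-5-ethenyl-5-methyloxolan-2-ol (both anomers) | OC1CC[C@](C)(C=C)O1 | intermediate
5 | isopropenylmagnesium bromide | C=C(C)[Mg]Br | starting material
6 | (6R)-2,6-dimethylocta-1,7-diene-3,6-diol (both C3 epimers) | C=C(C)C(O)CC[C@@](C)(O)C=C | intermediate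
7 | (4R)-2,4-dimethylcyclohex-2-ene-1,4-diol (both C1 epimers) | CC1=C[C@](C)(O)CCC1O | intermediate
8 | (4R)-4-hydroxy-2,4-dimethylcyclohex-2-en-1-one | CC1=C[C@](C)(O)CCC1=O | intermediate
9 | (4R)-2,4-dimethyl-4-(trimethylsilyloxy)cyclohex-2-en-1-one | CC1=C[C@](C)(O[Si](C)(C)C)CCC1=O | intermediate
10 | vinylmagnesium bromide | C=C[Mg]Br | starting material
11 | (3R,4R)-3-ethenyl-2,4-dimethyl-1,4-bis(trimethylsilyloxy)cyclohex-1-ene | C=C[C@@H]1C(C)=C(O[Si](C)(C)C)CC[C@@]1(C)O[Si](C)(C)C | intermediate
12 | allyl bromide | C=CCBr | starting material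
13 | lithium enolate from 11 (O–Li on C1, C1=C10) | C=C[C@@H]1C(C)=C(O[Li])CC[C@@]1(C)O[Si](C)(C)C | intermediate
14 | 4-O-trimethylsilyl ether of 15 | C=CC[C@]1(C)[C@@H](C=C)[C@](C)(O[Si](C)(C)C)CCC1=O | intermediate
15 | (2R,3R,4R)-3-ethenyl-4-hydroxy-2,4-dimethyl-2-(prop-2-enyl)cyclohexan-1-one (skeleton: C1 ketone, C10 β-methyl and α-allyl, C5 β-vinyl, C4 β-methyl and α-hydroxyl) | C=CC[C@]1(C)[C@@H](C=C)[C@](C)(O)CCC1=O | intermediate
16 | ring A 1β,4α-diol from 15 | C=CC[C@]1(C)[C@@H](C=C)[C@](C)(O)CC[C@H]1O | intermediate
17 | 1-O-tert-butyldimethylsilyl ether of 16 | C=CC[C@]1(C)[C@@H](C=C)[C@](C)(O)CC[C@H]1O[Si](C)(C)C(C)(C)C | intermediate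
18 | C6–C7 epoxide of 17 | C=CC[C@]1(C)[C@@H]([C@@H]2CO2)[C@](C)(O)CC[C@H]1O[Si](C)(C)C(C)(C)C | intermediate
19 | 4,6,7-triol (1-O-tert-butyldimethylsilyl) | C=CC[C@]1(C)[C@@H]([C@@H](O)CO)[C@](C)(O)CC[C@H]1O[Si](C)(C)C(C)(C)C | intermediate
20 | 7-O-triethylsilyl ether of 19 | C=CC[C@]1(C)[C@@H]([C@@H](O)CO[Si](CC)(CC)CC)[C@](C)(O)CC[C@H]1O[Si](C)(C)C(C)(C)C | intermediate
21 | 4,6-O-(di-tert-butylsilanediyl)-7-O-triethylsilyl derivative of 19 | C=CC[C@]1(C)[C@H]2[C@H](CO[Si](CC)(CC)CC)O[Si](C(C)(C)C)(C(C)(C)C)O[C@]2(C)CC[C@H]1O[Si](C)(C)C(C)(C)C | intermediate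
22 | C7 aldehyde (4,6-O-silylene, 1-O-tert-butyldimethylsilyl, C10 allyl) | C=CC[C@]1(C)[C@H]2[C@H](C=O)O[Si](C(C)(C)C)(C(C)(C)C)O[C@]2(C)CC[C@H]1O[Si](C)(C)C(C)(C)C | intermediate
23 | methyl propiolate | C#CC(=O)OC | starting material
24 | methyl 2-(diisobutylalumanyl)prop-2-enoate | C=C([Al](CC(C)C)CC(C)C)C(=O)OC | intermediate
25 | C7 carbinol bearing the methyl acrylate unit on C7 (both C7 epimers) | C=CC[C@]1(C)[C@H]2[C@H](C(O)C(=C)C(=O)OC)O[Si](C(C)(C)C)(C(C)(C)C)O[C@]2(C)CC[C@H]1O[Si](C)(C)C(C)(C)C | intermediate
26 | C7 acetate of 25 | C=CC[C@]1(C)[C@H]2[C@H](C(OC(C)=O)C(=C)C(=O)OC)O[Si](C(C)(C)C)(C(C)(C)C)O[C@]2(C)CC[C@H]1O[Si](C)(C)C(C)(C)C | intermediate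
27 | methyl (E)-2-(acetoxymethyl)enoate, C6 cis to CH2OAc, C10 allyl arm | C=CC[C@]1(C)[C@H]2[C@H](/C=C(\COC(C)=O)C(=O)OC)O[Si](C(C)(C)C)(C(C)(C)C)O[C@]2(C)CC[C@H]1O[Si](C)(C)C(C)(C)C | intermediate
28 | secondary ozonide of 27 at the allyl group | C1OC(C[C@]2(C)[C@H]3[C@H](/C=C(\COC(C)=O)C(=O)OC)O[Si](C(C)(C)C)(C(C)(C)C)O[C@]3(C)CC[C@H]2O[Si](C)(C)C(C)(C)C)OO1 | intermediate
29 | C8 aldehyde, precursor of the key step | O=CC[C@]1(C)[C@H]2[C@H](/C=C(\COC(C)=O)C(=O)OC)O[Si](C(C)(C)C)(C(C)(C)C)O[C@]2(C)CC[C@H]1O[Si](C)(C)C(C)(C)C | intermediate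
30 | bis(diiodosamarium) C8 alkoxide and C11–C12 ester enolate, C13 acetate still in place | COC(O[Sm](I)I)=C(COC(C)=O)[C@H]1[C@H](O[Si]3(C(C)(C)C)C(C)(C)C)[C@@H]2[C@@](C)(C[C@@H]1O[Sm](I)I)[C@H](O[Si](C)(C)C(C)(C)C)CC[C@@]2(C)O3 | intermediate
31 | methyl 1β-(tert-butyldimethylsilyloxy)-4α,6α-(di-tert-butylsilanediyldioxy)-8α-hydroxyeudesm-11(13)-en-12-oate | C=C(C(=O)OC)[C@H]1[C@H](O[Si]3(C(C)(C)C)C(C)(C)C)[C@@H]2[C@@](C)(C[C@@H]1O)[C@H](O[Si](C)(C)C(C)(C)C)CC[C@@]2(C)O3 | intermediate
32 | 8-O-acetate of 31 | C=C(C(=O)OC)[C@H]1[C@H](O[Si]3(C(C)(C)C)C(C)(C)C)[C@@H]2[C@@](C)(C[C@@H]1OC(C)=O)[C@H](O[Si](C)(C)C(C)(C)C)CC[C@@]2(C)O3 | intermediate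
33 | CNP0272656.1, methyl 8α-acetoxy-1β,4α,6α-trihydroxyeudesm-11(13)-en-12-oate | C=C(C(=O)OC)[C@H]1[C@H](O)[C@@H]2[C@@](C)(C[C@@H]1OC(C)=O)[C@H](O)CC[C@@]2(C)O | target

**Step count and risks**

Total steps: 19. Longest linear sequence: 19 steps, from 1 to 33.

Steps most likely to fail:

1. Step 17. What may go wrong: electron transfer to the 2-(acetoxymethyl)enoate with loss of acetate before ring closure, simple reduction or pinacol coupling of the aldehyde outrunning the 6-exo closure, or lactonisation of the C8 alkoxide onto C12. Fallback: the same C7–C8 bond is made from the same aldehyde 29 by two-electron chemistry. Pd(PPh3)4 (catalytic) and InI in THF at rt should convert the allylic acetate, through a π-allylpalladium complex, into the C13 allylindium species F1. Its γ-carbon C7 adds to the C8 aldehyde through a chair transition state with return of the C11=C13 double bond (umpolung carbonyl allylation). Aqueous work-up gives 31, where the route is rejoined.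

2. Step 10. What may go wrong: slow oxygen transfer to a vinyl group flanked by two fully substituted carbons, or poor facial selectivity at C6. Fallback: setting out from 17, stoichiometric OsO4·TMEDA in CH2Cl2 at −78 °C is used. The C4 hydroxyl hydrogen-bonds to the reagent and directs syn-dihydroxylation to the homoallylic vinyl group, giving the cyclic osmate ester F2. Cleavage with aqueous Na2SO3 gives triol 19 directly, where the route is rejoined without passing through 18.

3. Step 8. What may go wrong: poor facial selectivity in hydride delivery to a conformationally mobile ketone. Fallback: setting out from 15, substrate control is replaced by catalyst control in a Corey–Bakshi–Shibata reduction [(S)-2-methyl-CBS-oxazaborolidine, catecholborane, toluene, −78 °C]. The catalyst distinguishes the quaternary C10 side from the C2 methylene side of the carbonyl and should deliver hydride to the face that gives the 1β-alcohol. The route is rejoined at 16 and no new compound is formed.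

**Further compounds**

F1 | step 17 | C13 allylindium acetate iodide derived from 29 | O=CC[C@]1(C)[C@H]2[C@H](C=C(C[In](I)OC(C)=O)C(=O)OC)O[Si](C(C)(C)C)(C(C)(C)C)O[C@]2(C)CC[C@H]1O[Si](C)(C)C(C)(C)C
F2 | step 10 | cyclic C6,C7 osmate ester of 19 as its TMEDA adduct | C=CC[C@]1(C)[C@@H]([C@@H]2CO[Os](=O)(=O)O2)[C@](C)(O)CC[C@H]1O[Si](C)(C)C(C)(C)C.CN(C)CCN(C)C
F0 | step 8 | none | none
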